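**Proposed synthesis of 5,3',5'-trihydroxy-6,7,2'-trimethoxyflavone (11) by late C5'–H borylation–oxidation**

## The problem

The target 11 is a 4H-chromen-4-one in which the benzo ring A (C5–C8) is fused to the pyranone ring C (O1, C2, C3, C4) and C2 carries the aryl ring B (C1'–C6'). It has no stereocentre, so nothing has to be set or relayed. The difficulty is the placing of six oxygen substituents and the distinction of three free hydroxyls (C5, C3', C5') from three methyl ethers (C6, C7, C2'). Ring A maps onto commodity 3,4,5-trioxygenated benzenes. Ring B has the uncommon 1-aryl-2,3,5-trioxygenation, with the C2' methyl ether wedged between the C1'–C2 bond and the C3' hydroxyl, and building blocks of that pattern are scarce.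

Several groups limit the choice of reagents:
- the pyranone opens with hot hydroxide, and its C2=C3 bond is attacked by dioxirane-type oxidants and by hydride;
- the C6 methoxy group is lost under forcing Lewis acid once O5 is bound to the acid;
- the 4-methoxyphenol unit of ring B (C5'–OH para to C2'–OMe) is easily over-oxidised.

The feature that opens the route is that C1', C2' and C3' carry contiguous substituents. C5'–H is therefore the only aromatic C–H of the flavone with hydrogen on both neighbouring carbons. C4'–H and C6'–H each have one ortho substituent, C8–H lies between C8a and the C7 methoxy group, and C3–H lies between C2 and C4. The most accessible C–H is thus exactly where the last hydroxyl is missing. A second handle is the C5 methyl ether, peri to the C4 carbonyl, which a boron Lewis acid removes by chelation.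

## Retrosynthesis

**11 ⇒ 10.** The O5–CH3 and O3'–CH(CH3)2 bonds are cut last and together. The precursor 10 is the C5 methyl, C3' isopropyl ether of the target. BCl3 is asked to discriminate a chelated methyl ether and a secondary alkyl ether from three ordinary methyl ethers. The 3'-oxygen needs a group without aromatic C–H (a benzyl ring would itself be borylated) that is inert to hydroxide, to hot iodine/DMSO and to peroxide. An acetal fails the iodine/DMSO test and a silyl ether fails the hydroxide test. Isopropyl passes all of them and leaves in the same operation as the C5 methyl group.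

**10 ⇒ 7 + 8 (through 9).** The C5'–O bond is cut. Carrying this oxygen from the start would demand a 2,3,5-trioxygenated benzaldehyde with three differentiated oxygens. Electrophilic substitution on the flavone would go to C8 of ring A. A sterically controlled C–H borylation of 7 with bis(pinacolato)diboron 8, then oxidation of boronate 9, puts the oxygen on C5' for the structural reason given above. The precursor 7 has a ring B that comes from a common catechol aldehyde. The forward step must be site-selective and must leave the pyranone untouched.

**7 ⇒ 6.** The O1–C2 bond of ring C is cut and the C2=C3 unsaturation removed, which leads to the 2'-hydroxychalcone 6. A carbonylative alkynone annulation was weighed for this ring closure. It needs a hindered 2,6-disubstituted iodophenol, carbon monoxide, and control of six- against five-membered closure. The iodine/DMSO oxidative cyclisation is established on exactly this ring A pattern and only asks that the ring B protecting group be acid-proof.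

**6 ⇒ 5 + 3.** The C2–C3 bond (flavone numbering, the chalcone alkene) is cut by a retro-aldol condensation. This is the convergent point: acetophenone 5 carries ring A and aldehyde 3 carries ring B. The aldehyde cannot enolise, so only one condensation mode exists.

**5 ⇒ 4.** The aryl–acyl bond C4a–C4 is cut. In 3,4,5-trimethoxyphenol 4 the two ortho positions are equivalent and the para position is blocked, so a Friedel–Crafts acetylation can give only one ketone.

**3 ⇒ 2 ⇒ 1.** The two O–alkyl bonds of ring B are cut in a fixed order. In the dianion of 2,3-dihydroxybenzaldehyde 1 the C3 phenoxide is the more nucleophilic, so isopropyl enters there first to give 2. The chelated C2 hydroxyl is then methylated to give 3.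

## Roads not taken

**Alternative 1:** Ring B is built de novo by a Moore ring expansion. The cut is C5'–C6'. Heating racemic 4-(3,3-diethoxyprop-1-en-2-yl)-4-methoxy-3-(propan-2-yloxy)cyclobut-2-en-1-one A1 in xylene would open the four-membered ring to a dienylketene. Six-electron closure and tautomerisation would give 3-(diethoxymethyl)-4-methoxy-5-(propan-2-yloxy)phenol A2.
- Merits: all four ring B substituents are fixed by construction, and the C5' hydroxyl emerges already differentiated from the C3' ether. In regiochemical certainty this road is better than the chosen one, which rests on a steric preference in a late metal-catalysed step.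
- Weak points: A1 needs a mono-alkoxy cyclobutenedione precursor, a regioselective addition of an acetal-bearing alkenyl metal and O-methylation of a tertiary alkoxide. A2 is still only a ring B aldehyde equivalent. It must be protected at the phenol, unmasked and carried through the whole flavone assembly.
- Comparison: the route would be roughly twice as long. The chosen plan sets against the regiochemical certainty of this road seven steps from commodity aromatics and a halogen-based backup that restores regiochemical certainty if needed.

**Alternative 2:** Ring C is closed by anodic dehydrogenative C–O coupling. The cut is O1–C8a. Constant-current oxidation of 1-[2-methoxy-3,5-bis(pivaloyloxy)phenyl]-3-(2,3,4-trimethoxyphenyl)propane-1,3-dione A3 (graphite anode, hexafluoroisopropanol, Bu4NBF4) would join the enol oxygen to ring A and give 2-[3,5-bis(pivaloyloxy)-2-methoxyphenyl]-5,6,7-trimethoxy-4H-chromen-4-one A4.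
- Merits: no ortho-hydroxyl is needed on ring A, no chemical oxidant is used, and the C5' oxygen is present from the start, so no site-selectivity question arises late.
- Weak points: the diketone has two enol oxygens and two electron-rich rings, so closure onto ring B is a competing path that only the pivalates discourage. The trimethoxyarene radical cation can also be trapped by solvent. This kind of aryl C–H oxygenation has not been established for 1,3-diketones giving flavones. The scarce 2,3,5-trioxygenated ring B acid is still required, which is the real supply problem.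
- Comparison: the gain on ring A is small, since the ortho-hydroxy ketone 5 is one step from phenol 4. The chosen plan keeps its one uncertain step within a reaction class well documented for arenes of this substitution type, and it uses a common ring B block.

**Alternative 3:** Ring A is folded biomimetically. The cut is C4a–C5. Base would convert racemic methyl 4-{6-[3,5-bis(benzyloxy)-2-methoxyphenyl]-4-oxo-4H-pyran-2-yl}-2-methoxy-3-oxobutanoate A5 into a vinylogous dienolate. Its C4a would attack the ester carbon and expel methanol, and aromatisation would give 2-[3,5-bis(benzyloxy)-2-methoxyphenyl]-5,7-dihydroxy-6-methoxy-4H-chromen-4-one A6.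
- Merits: ring A arrives with C5–OH free and C6–OMe in place. Only a selective methylation of the non-chelated C7 hydroxyl and a hydrogenolysis over Pd/C remain. This endgame is milder than a BCl3 dealkylation and is in that respect better than the chosen one.
- Weak points: the most acidic proton of A5 is on the methoxy-bearing carbon between ketone and ester, not on the C8 methylene. A dianion is therefore needed, and O-acylation to a fused pyranopyranone competes. Building A5 takes several steps. The ring B part is again the scarce 2,3,5-trioxygenated block.
- Comparison: the chosen plan sets against the milder endgame a chelation-controlled demethylation that is standard for 5,6,7-trimethoxyflavones, a shorter sequence, and ring A chemistry that needs no development.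

Key step: step 6

## Route

**Step 1**
Reactants: 1 2,3-dihydroxybenzaldehyde
Product: 2 2-hydroxy-3-(propan-2-yloxy)benzaldehyde
Conditions: NaH (2.2 equiv), DMSO, 20 °C; then 2-bromopropane (1.3 equiv), 20 → 45 °C; aq. HCl
Reagents that add atoms: 2-bromopropane, CC(C)Br
Why: Regioselective Williamson alkylation of a catechol dianion: the C2 phenoxide is held by the ortho formyl group through chelation and conjugation, so the C3 phenoxide is the stronger nucleophile and takes the electrophile.

**Step 2**
Reactants: 2 2-hydroxy-3-(propan-2-yloxy)benzaldehyde
Product: 3 2-methoxy-3-(propan-2-yloxy)benzaldehyde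
Conditions: MeI (1.5 equiv), K2CO3 (2 equiv), DMF, 40 °C
Reagents that add atoms: iodomethane, CI
Why: Williamson methylation of the remaining, chelated phenol, as in the routine conversion of ortho-hydroxybenzaldehydes into their methyl ethers; the aldehyde and the isopropyl ether are inert to carbonate.

**Step 3**
Reactants: 4 3,4,5-trimethoxyphenol
Product: 5 1-(6-hydroxy-2,3,4-trimethoxyphenyl)ethan-1-one
Conditions: AcOH, BF3·OEt2 (3 equiv), 90 °C; then aq. NaOAc
Reagents that add atoms: acetic acid, CC(=O)O
Why: Friedel–Crafts ortho-acylation of a phenol under BF3 (O-acylation and Fries-type transfer to carbon); the two ortho positions are equivalent and the para position is blocked, so only one ketone can form.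

**Step 4**
Reactants: 5 1-(6-hydroxy-2,3,4-trimethoxyphenyl)ethan-1-one; 3 2-methoxy-3-(propan-2-yloxy)benzaldehyde
Product: 6 (2E)-1-(6-hydroxy-2,3,4-trimethoxyphenyl)-3-[2-methoxy-3-(propan-2-yloxy)phenyl]prop-2-en-1-one
Conditions: 50% aq. KOH, EtOH, 20 °C; then 2 M HCl to pH 3
Reagents that add atoms: none
Why: Claisen–Schmidt condensation of a methyl ketone with a non-enolisable aldehyde; E1cB loss of water under equilibrating conditions gives the E alkene, and all ether groups are stable to hydroxide.

**Step 5**
Reactants: 6 (2E)-1-(6-hydroxy-2,3,4-trimethoxyphenyl)-3-[2-methoxy-3-(propan-2-yloxy)phenyl]prop-2-en-1-one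
Product: 7 5,6,7-trimethoxy-2-[2-methoxy-3-(propan-2-yloxy)phenyl]-4H-chromen-4-one
Conditions: I2 (10 mol%), DMSO, 130 °C; aq. Na2S2O3
Reagents that add atoms: none
Why: Iodine/DMSO oxidative cyclisation of a 2'-hydroxychalcone: 6-endo-trig oxa-Michael addition of the phenol forms O1–C2, α-iodination and loss of HI introduce C2=C3, and DMSO reoxidises HI to iodine; the isopropyl ether, unlike an acetal, withstands the traces of HI.

**Step 6**
Reactants: 7 5,6,7-trimethoxy-2-[2-methoxy-3-(propan-2-yloxy)phenyl]-4H-chromen-4-one; 8 bis(pinacolato)diboron
Product: 10 2-[5-hydroxy-2-methoxy-3-(propan-2-yloxy)phenyl]-5,6,7-trimethoxy-4H-chromen-4-one, via C5' pinacol boronate 9 (not isolated)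
Conditions: [Ir(OMe)(cod)]2 (2.5 mol%), 4,4'-di-tert-butyl-2,2'-bipyridine (5 mol%), 8 (1.3 equiv), THF, 80 °C; then 30% aq. H2O2, 2 M aq. NaOH, THF, 0 °C; aq. Na2S2O3, pH 5
Reagents that add atoms: hydrogen peroxide, OO (supplies the phenolic oxygen)
Why: The monovalent iridium precatalyst [Ir(OMe)(cod)]2, the bipyridine and 8 give the 16-electron trivalent iridium complex (dtbpy)Ir(Bpin)3, which cleaves the least hindered aromatic C–H bond by oxidative addition to a pentavalent iridium aryl hydride and releases boronate 9 by C–B reductive elimination, 8 regenerating the tris(boryl) with loss of HBpin. Hydroperoxide then adds to boron and the aryl group migrates from boron to oxygen at the same carbon, so hydrolysis gives the C5' phenol 10; this is the known sterically controlled iridium C–H borylation of arenes with one-flask oxidation to phenols, in which 1,2,3-trisubstituted benzenes react at C5. No ring is closed and no stereocentre is formed. The step needs site selectivity for C5'–H over C4'–H, C6'–H, C3–H and C8–H: C5'–H alone has hydrogen on both neighbours, C4'–H is shielded by the branched isopropoxy group, C6'–H by the chromone, and C3–H and C8–H are flanked on both sides. The C4 carbonyl cannot steer the catalyst to its peri position because C5 carries a methoxy group, and the isopropyl ether offers neither an aromatic C–H nor an O–B bond that could direct borylation to C4'. Alkaline peroxide at 0 °C is chosen because the aryl-substituted C2=C3 bond of a flavone is slow to undergo nucleophilic epoxidation, whereas dioxirane-forming oxidants would attack it.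

**Step 7**
Reactants: 10 2-[5-hydroxy-2-methoxy-3-(propan-2-yloxy)phenyl]-5,6,7-trimethoxy-4H-chromen-4-one
Product: 11 2-(3,5-dihydroxy-2-methoxyphenyl)-5-hydroxy-6,7-dimethoxy-4H-chromen-4-one
Conditions: BCl3 (1 M in CH2Cl2, 6 equiv), CH2Cl2, −78 → 0 °C; MeOH, then 1 M aq. HCl, 40 °C
Reagents that add atoms: none
Why: Lewis-acid ether cleavage with two built-in selectivities: boron held between the C4 carbonyl and O5 activates only the peri methyl group for chloride attack (chelation-controlled demethylation of 5-methoxyflavones), and the secondary isopropyl–oxygen bond is cleaved by BCl3 far more readily than a methyl–oxygen bond, as is known for aryl isopropyl ethers beside methyl ethers; the C6, C7 and C2' methyl ethers have neither feature and should remain.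

## Compound list

1 | 2,3-dihydroxybenzaldehyde | O=Cc1cccc(O)c1O | starting material
2 | 2-hydroxy-3-(propan-2-yloxy)benzaldehyde | CC(C)Oc1cccc(C=O)c1O | intermediate
3 | 2-methoxy-3-(propan-2-yloxy)benzaldehyde | CC(C)Oc1cccc(C=O)c1OC | intermediate
4 | 3,4,5-trimethoxyphenol | COc1cc(O)cc(OC)c1OC | starting material
5 | 1-(6-hydroxy-2,3,4-trimethoxyphenyl)ethan-1-one | CC(=O)c1c(O)cc(OC)c(OC)c1OC | intermediate
6 | (2E)-1-(6-hydroxy-2,3,4-trimethoxyphenyl)-3-[2-methoxy-3-(propan-2-yloxy)phenyl]prop-2-en-1-one | COc1cc(O)c(C(=O)/C=C/c2cccc(OC(C)C)c2OC)c(OC)c1OC | intermediate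
7 | 5,6,7-trimethoxy-2-[2-methoxy-3-(propan-2-yloxy)phenyl]-4H-chromen-4-one | COc1cc2oc(-c3cccc(OC(C)C)c3OC)cc(=O)c2c(OC)c1OC | intermediate
8 | bis(pinacolato)diboron | CC1(C)OB(OC1(C)C)B1OC(C)(C)C(C)(C)O1 | starting material
9 | 5,6,7-trimethoxy-2-[2-methoxy-3-(propan-2-yloxy)-5-(4,4,5,5-tetramethyl-1,3,2-dioxaborolan-2-yl)phenyl]-4H-chromen-4-one | COc1cc2oc(-c3cc(B4OC(C)(C)C(C)(C)O4)cc(OC(C)C)c3OC)cc(=O)c2c(OC)c1OC | intermediate
10 | 2-[5-hydroxy-2-methoxy-3-(propan-2-yloxy)phenyl]-5,6,7-trimethoxy-4H-chromen-4-one | COc1cc2oc(-c3cc(O)cc(OC(C)C)c3OC)cc(=O)c2c(OC)c1OC | intermediate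
11 | 2-(3,5-dihydroxy-2-methoxyphenyl)-5-hydroxy-6,7-dimethoxy-4H-chromen-4-one | COc1cc2oc(-c3cc(O)cc(O)c3OC)cc(=O)c2c(O)c1OC | target

## Step count and least certain steps

Total step count: 7. Longest linear sequence: 6 steps (1 → 2 → 3 → 6 → 7 → 10 → 11, steps 1, 2, 4, 5, 6 and 7). The ring A branch joins after one step (step 3).

**Step 6 (key step).**
- What may go wrong: loss of site control, with boron entering at C4' or C6' of ring B or at C8 of ring A. The catalyst may also be arrested by binding to the pyranone carbonyl, and the HBpin formed may reduce the C2=C3 bond. In the oxidation, the 4-methoxyphenol unit of 10 may be over-oxidised.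
- Fallback: it sets out from 2 and returns at 9, and it fixes the C5' position by electrophilic substitution before the flavone exists.
  - Bromination of 2 (Br2, NaOAc, AcOH, 20 °C) para to the free hydroxyl should give 5-bromo-2-hydroxy-3-(propan-2-yloxy)benzaldehyde F1.
  - Methylation as in step 2 gives 5-bromo-2-methoxy-3-(propan-2-yloxy)benzaldehyde F2.
  - Condensation with 5 as in step 4 gives (2E)-3-[5-bromo-2-methoxy-3-(propan-2-yloxy)phenyl]-1-(6-hydroxy-2,3,4-trimethoxyphenyl)prop-2-en-1-one F3.
  - Iodine/DMSO closure as in step 5 gives 2-[5-bromo-2-methoxy-3-(propan-2-yloxy)phenyl]-5,6,7-trimethoxy-4H-chromen-4-one F4.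
  - Miyaura borylation of F4 with 8 (PdCl2(dppf), KOAc, dioxane, 90 °C; zerovalent palladium inserts into the C–Br bond) gives boronate 9, which is oxidised to 10 as in step 6.

**Step 7.**
- What may go wrong: over-dealkylation. Once O5 is bound to boron, the neighbouring C6 methoxy group can be chelated and cleaved if warming is needed to remove the isopropyl group. Alternatively the isopropyl ether may be removed incompletely at temperatures that spare C6.
- Fallback: it sets out from 1 and 4 and returns at 11. The 3'-oxygen is carried as a methoxymethyl acetal, which BCl3 removes at −78 °C, so that only the chelated methyl ether has to be cut and no warming is needed. This acetal would not survive hot iodine/DMSO, so ring C is then built under basic conditions from an alkyne.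
  - Dianion alkylation of 1 with chloromethyl methyl ether (NaH, DMSO) should give 2-hydroxy-3-(methoxymethoxy)benzaldehyde F5.
  - Methylation (MeI, K2CO3, DMF) gives 2-methoxy-3-(methoxymethoxy)benzaldehyde F6.
  - Ohira–Bestmann homologation (dimethyl (1-diazo-2-oxopropyl)phosphonate, K2CO3, MeOH) gives 1-ethynyl-2-methoxy-3-(methoxymethoxy)benzene F7.
  - Iodination of 4 (N-iodosuccinimide, MeCN, 0 °C) gives 2-iodo-3,4,5-trimethoxyphenol F8.
  - Carbonylative Sonogashira coupling of F7 with F8 and amine-mediated 6-endo closure (PdCl2(dppf), CO, Et2NH, 100 °C) gives 5,6,7-trimethoxy-2-[2-methoxy-3-(methoxymethoxy)phenyl]-4H-chromen-4-one F9.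
  - Borylation under the conditions of step 6 gives 5,6,7-trimethoxy-2-[2-methoxy-3-(methoxymethoxy)-5-(4,4,5,5-tetramethyl-1,3,2-dioxaborolan-2-yl)phenyl]-4H-chromen-4-one F10.
  - Peroxide oxidation gives 2-[5-hydroxy-2-methoxy-3-(methoxymethoxy)phenyl]-5,6,7-trimethoxy-4H-chromen-4-one F11.
  - BCl3 (CH2Cl2, −78 → 0 °C) then removes the acetal and the C5 methyl group to give 11.

**Step 1.**
- What may go wrong: slow substitution at the secondary bromide, with elimination to propene consuming the electrophile, and erosion of regioselectivity by alkylation at O2 when excess bromide and heat are used to compensate.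
- Fallback: it sets out from 1 and returns at 2, and it replaces selective alkylation by selective dealkylation.
  - Exhaustive alkylation (2-bromopropane, K2CO3, DMF, 70 °C) gives 2,3-bis(propan-2-yloxy)benzaldehyde F12.
  - BCl3 (1.05 equiv, CH2Cl2, −78 °C) then cleaves only the ether ortho to the formyl group through the six-membered chelate and gives 2.

## Further compounds

F1 | step 6 | 5-bromo-2-hydroxy-3-(propan-2-yloxy)benzaldehyde | CC(C)Oc1cc(Br)cc(C=O)c1O
F2 | step 6 | 5-bromo-2-methoxy-3-(propan-2-yloxy)benzaldehyde | CC(C)Oc1cc(Br)cc(C=O)c1OC
F3 | step 6 | (2E)-3-[5-bromo-2-methoxy-3-(propan-2-yloxy)phenyl]-1-(6-hydroxy-2,3,4-trimethoxyphenyl)prop-2-en-1-one | COc1cc(O)c(C(=O)/C=C/c2cc(Br)cc(OC(C)C)c2OC)c(OC)c1OC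
F4 | step 6 | 2-[5-bromo-2-methoxy-3-(propan-2-yloxy)phenyl]-5,6,7-trimethoxy-4H-chromen-4-one | COc1cc2oc(-c3cc(Br)cc(OC(C)C)c3OC)cc(=O)c2c(OC)c1OC
F5 | step 7 | 2-hydroxy-3-(methoxymethoxy)benzaldehyde | COCOc1cccc(C=O)c1O
F6 | step 7 | 2-methoxy-3-(methoxymethoxy)benzaldehyde | COCOc1cccc(C=O)c1OC
F7 | step 7 | 1-ethynyl-2-methoxy-3-(methoxymethoxy)benzene | COCOc1cccc(C#C)c1OC
F8 | step 7 | 2-iodo-3,4,5-trimethoxyphenol | COc1cc(O)c(I)c(OC)c1OC
F9 | step 7 | 5,6,7-trimethoxy-2-[2-methoxy-3-(methoxymethoxy)phenyl]-4H-chromen-4-one | COCOc1cccc(-c2cc(=O)c3c(OC)c(OC)c(OC)cc3o2)c1OC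
F10 | step 7 | 5,6,7-trimethoxy-2-[2-methoxy-3-(methoxymethoxy)-5-(4,4,5,5-tetramethyl-1,3,2-dioxaborolan-2-yl)phenyl]-4H-chromen-4-one | COCOc1cc(B4OC(C)(C)C(C)(C)O4)cc(-c2cc(=O)c3c(OC)c(OC)c(OC)cc3o2)c1OC
F11 | step 7 | 2-[5-hydroxy-2-methoxy-3-(methoxymethoxy)phenyl]-5,6,7-trimethoxy-4H-chromen-4-one | COCOc1cc(O)cc(-c2cc(=O)c3c(OC)c(OC)c(OC)cc3o2)c1OC
F12 | step 1 | 2,3-bis(propan-2-yloxy)benzaldehyde | CC(C)Oc1cccc(C=O)c1OC(C)C
A1 | alternative 1 | 4-(3,3-diethoxyprop-1-en-2-yl)-4-methoxy-3-(propan-2-yloxy)cyclobut-2-en-1-one (racemic) | CCOC(OCC)C(=C)C1(OC)C(OC(C)C)=CC1=O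
A2 | alternative 1 | 3-(diethoxymethyl)-4-methoxy-5-(propan-2-yloxy)phenol | CCOC(OCC)c1cc(O)cc(OC(C)C)c1OC
A3 | alternative 2 | 1-[2-methoxy-3,5-bis(pivaloyloxy)phenyl]-3-(2,3,4-trimethoxyphenyl)propane-1,3-dione | COc1ccc(C(=O)CC(=O)c2cc(OC(=O)C(C)(C)C)cc(OC(=O)C(C)(C)C)c2OC)c(OC)c1OC
A4 | alternative 2 | 2-[3,5-bis(pivaloyloxy)-2-methoxyphenyl]-5,6,7-trimethoxy-4H-chromen-4-one | COc1cc2oc(-c3cc(OC(=O)C(C)(C)C)cc(OC(=O)C(C)(C)C)c3OC)cc(=O)c2c(OC)c1OC
A5 | alternative 3 | methyl 4-{6-[3,5-bis(benzyloxy)-2-methoxyphenyl]-4-oxo-4H-pyran-2-yl}-2-methoxy-3-oxobutanoate (racemic) | COC(=O)C(OC)C(=O)Cc1cc(=O)cc(-c2cc(OCc3ccccc3)cc(OCc3ccccc3)c2OC)o1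
A6 | alternative 3 | 2-[3,5-bis(benzyloxy)-2-methoxyphenyl]-5,7-dihydroxy-6-methoxy-4H-chromen-4-one | COc1c(O)cc2oc(-c3cc(OCc4ccccc4)cc(OCc4ccccc4)c3OC)cc(=O)c2c1O
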